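The pyranone (ring C) is disconnected at C3–C4 and O1–C8a. On ring A the three oxygen-bearing carbons C8a, C5 and C7 are mutually meta and lie ortho, ortho and para to C4a, which carries the C4 carbonyl. Ring A can therefore enter as a 2,4,6-trifluorobenzoyl unit in which every fluoride is carbonyl-activated. In one telescoped operation the magnesium enolate of an α-prenyl aryl ketone is C-aroylated and the 1,3-diketone enolate oxygen displaces one ortho fluoride, closing ring C with the 3-prenyl and 2-aryl groups in place. The precursor is 1-[4-(allyloxy)-2-methoxyphenyl]-5-methylhex-4-en-1-one; the remaining fluorides later become allyl ethers, and all allyl groups leave together.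

Key step: step 3

Remark 1: the target has no stereocentre and no stereogenic double bond (the prenyl alkene carries two identical methyl groups), so it is achiral and no enantiocontrol is needed.
Remark 2: 1-(4-hydroxy-2-methoxyphenyl)ethanone (isopaeonol) is taken to be a catalogue compound, as are allyl bromide, prenyl bromide, allyl alcohol and 2,4,6-trifluorobenzoyl chloride.

Step 1
Reactants: 1 1-(4-hydroxy-2-methoxyphenyl)ethanone; 2 allyl bromide
Product: 3 1-[4-(allyloxy)-2-methoxyphenyl]ethanone
Conditions: K2CO3 (1.5 equiv), allyl bromide (1.2 equiv), acetone, reflux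
Reagents that add atoms: allyl bromide (compound 2), C=CCBr
Why: Williamson ether synthesis, in which the carbonate-generated phenoxide is O-alkylated by the primary allylic bromide (SN2) while the methyl ketone is not enolised by this weak base.

Step 2
Reactants: 3 1-[4-(allyloxy)-2-methoxyphenyl]ethanone; 4 prenyl bromide (1-bromo-3-methylbut-2-ene)
Product: 6 1-[4-(allyloxy)-2-methoxyphenyl]-5-methylhex-4-en-1-one, via lithium enolate 5 (not isolated)
Conditions: LDA (commercial solution, 1.05 equiv), THF, −78 °C; then prenyl bromide (0.95 equiv), DMPU, −78 → 0 °C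
Reagents that add atoms: prenyl bromide (compound 4), CC(C)=CCBr
Why: Kinetic lithium enolate alkylation, in which irreversible deprotonation of the only enolisable position (the acetyl CH3) is followed by SN2 attack at the primary carbon of the allylic bromide, and low temperature with the halide in slight deficit should limit proton exchange and hence double alkylation.

Step 3
Reactants: 6 1-[4-(allyloxy)-2-methoxyphenyl]-5-methylhex-4-en-1-one; 7 2,4,6-trifluorobenzoyl chloride
Product: 10 2-[4-(allyloxy)-2-methoxyphenyl]-5,7-difluoro-3-(3-methylbut-2-en-1-yl)-4H-chromen-4-one, via bromomagnesium enolate 8 (not isolated), via prenylated 1,3-diketone 9 (not isolated)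
Conditions: MgBr2·OEt2 (2.5 equiv), i-Pr2NEt (3 equiv), 7 (1.1 equiv), CH2Cl2, 0 °C → rt; aqueous wash, solvent exchange; then K2CO3 (2 equiv), DMF, 60 °C (crude 9)
Reagents that add atoms: 2,4,6-trifluorobenzoyl chloride (compound 7), O=C(Cl)c1c(F)cc(F)cc1F
Why: Magnesium(II) binds the ketone carbonyl (assisted by the 2-methoxy oxygen) so that i-Pr2NEt can remove an α-proton (soft enolisation), and the magnesium enolate 8 attacks the acid chloride through carbon (Claisen-type C-acylation) to give diketone 9; the carbonate-derived enolate of 9 then adds through its B-ring-side oxygen to an ortho C–F carbon (the future C8a) and expels fluoride via a Meisenheimer anion stabilised by the C4 carbonyl and the other two fluorines (intramolecular SNAr). The closest known chemistry is the direct C-acylation of ketones with acid chlorides under MgBr2/amine soft enolisation, combined with the chromone and flavone synthesis from 1-(2-fluoroaryl)-1,3-diketones or from ketone enolates and 2-fluorobenzoyl chlorides by acylation–SNAr. The pyranone closes as a six-membered ring by O-attack on an sp2 carbon, 6-endo-trig with respect to the carbonyl-conjugated C4a=C8a bond (equally 6-exo-trig on C8=C8a in the other Kekulé form), a favoured mode; attack by the other diketone oxygen would require a four-membered ring. No stereocentre is created, because the C2 methine of 9 is configurationally labile and ends as the sp2 carbon C3. The step needs C- over O-acylation, which the tightly oxygen-bound magnesium enolate should secure, and a single cyclisation site, which follows from the equivalence of the two ortho fluorides; 6 has only one enolisable position, and the near-stoichiometric charge of 7 limits over-acylation of 9.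

Step 4
Reactants: 10 2-[4-(allyloxy)-2-methoxyphenyl]-5,7-difluoro-3-(3-methylbut-2-en-1-yl)-4H-chromen-4-one; 11 allyl alcohol
Product: 13 5,7-bis(allyloxy)-2-[4-(allyloxy)-2-methoxyphenyl]-3-(3-methylbut-2-en-1-yl)-4H-chromen-4-one, via 7-allyloxy-5-fluoro monoether 12 (not isolated)
Conditions: allyl alcohol (6 equiv), NaH (5 equiv), THF, 0 °C (alkoxide preformed, no NaH left); then 10, THF–DMSO, rt → 60 °C
Reagents that add atoms: allyl alcohol (compound 11), C=CCO
Why: Nucleophilic aromatic substitution by addition–elimination, in which the C7 and C5 fluorides (para and ortho to the C4 carbonyl) are displaced in turn by allyloxide, the para fluoride expected first in a dipolar aprotic medium, while the 2-aryl-3-alkyl substitution shields C2 from conjugate attack and the temperature stays far below that of an aromatic Claisen rearrangement.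

Step 5
Reactants: 13 5,7-bis(allyloxy)-2-[4-(allyloxy)-2-methoxyphenyl]-3-(3-methylbut-2-en-1-yl)-4H-chromen-4-one
Product: 14 2-(4-hydroxy-2-methoxyphenyl)-5,7-dihydroxy-3-(3-methylbut-2-en-1-yl)-4H-chromen-4-one (target)
Conditions: Pd(PPh3)4 (10 mol%), morpholine (10 equiv), degassed THF, rt; dilute citric acid work-up
Reagents that add atoms: none
Why: Tsuji–Trost-type deallylation, in which Pd(0) ionises each aryl allyl ether to a π-allyl complex and a phenoxide and excess morpholine captures the allyl unit irreversibly, conditions that should leave the prenyl group, the methyl ether and the pyranone untouched.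

Compound list
1 | 1-(4-hydroxy-2-methoxyphenyl)ethanone | CC(=O)c1ccc(O)cc1OC | starting material
2 | allyl bromide (3-bromoprop-1-ene) | C=CCBr | starting material
3 | 1-[4-(allyloxy)-2-methoxyphenyl]ethanone | CC(=O)c1ccc(OCC=C)cc1OC | intermediate
4 | prenyl bromide (1-bromo-3-methylbut-2-ene) | CC(C)=CCBr | starting material
5 | lithium 1-[4-(allyloxy)-2-methoxyphenyl]ethen-1-olate (lithium enolate of 3) | [Li+].[O-]C(=C)c1ccc(OCC=C)cc1OC | intermediate (not isolated)
6 | 1-[4-(allyloxy)-2-methoxyphenyl]-5-methylhex-4-en-1-one | C=CCOc1ccc(C(=O)CCC=C(C)C)c(OC)c1 | intermediate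
7 | 2,4,6-trifluorobenzoyl chloride | O=C(Cl)c1c(F)cc(F)cc1F | starting material
8 | bromomagnesium 1-[4-(allyloxy)-2-methoxyphenyl]-5-methylhexa-1,4-dien-1-olate (enolate of 6, drawn as the expected Z isomer; geometry immaterial) | C=CCOc1ccc(/C(O[Mg]Br)=C/CC=C(C)C)c(OC)c1 | intermediate (not isolated)
9 | 1-[4-(allyloxy)-2-methoxyphenyl]-2-(3-methylbut-2-en-1-yl)-3-(2,4,6-trifluorophenyl)propane-1,3-dione (racemic, configurationally labile at C2) | C=CCOc1ccc(C(=O)C(CC=C(C)C)C(=O)c2c(F)cc(F)cc2F)c(OC)c1 | intermediate (not isolated)
10 | 2-[4-(allyloxy)-2-methoxyphenyl]-5,7-difluoro-3-(3-methylbut-2-en-1-yl)-4H-chromen-4-one | C=CCOc1ccc(-c2oc3cc(F)cc(F)c3c(=O)c2CC=C(C)C)c(OC)c1 | intermediate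
11 | allyl alcohol (prop-2-en-1-ol) | C=CCO | starting material
12 | 7-(allyloxy)-2-[4-(allyloxy)-2-methoxyphenyl]-5-fluoro-3-(3-methylbut-2-en-1-yl)-4H-chromen-4-one | C=CCOc1ccc(-c2oc3cc(OCC=C)cc(F)c3c(=O)c2CC=C(C)C)c(OC)c1 | intermediate (not isolated)
13 | 5,7-bis(allyloxy)-2-[4-(allyloxy)-2-methoxyphenyl]-3-(3-methylbut-2-en-1-yl)-4H-chromen-4-one | C=CCOc1ccc(-c2oc3cc(OCC=C)cc(OCC=C)c3c(=O)c2CC=C(C)C)c(OC)c1 | intermediate
14 | 2-(4-hydroxy-2-methoxyphenyl)-5,7-dihydroxy-3-(3-methylbut-2-en-1-yl)-4H-chromen-4-one (achiral) | COc1cc(O)ccc1-c1oc2cc(O)cc(O)c2c(=O)c1CC=C(C)C | target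

Total step count: 5
Longest linear sequence: 5 steps (1 → 3 → 6 → 10 → 13 → 14)

Steps most likely to fail

Step 3. The congested trisubstituted enolate may acylate on oxygen instead of carbon, or enolisation under the mild amine base may be incomplete. The fallback replaces the acylation by an aldol addition, where O-acylation cannot occur, followed by oxidation. It sets out from 6: LDA in THF at −78 °C and 2,4,6-trifluorobenzaldehyde, with a cold acetic acid quench, should give the aldol adduct 1-[4-(allyloxy)-2-methoxyphenyl]-2-[hydroxy(2,4,6-trifluorophenyl)methyl]-5-methylhex-4-en-1-one F1 as a diastereomer mixture, both stereocentres being erased later. Dess–Martin periodinane with NaHCO3 in CH2Cl2 should then oxidise the secondary alcohol to the 1,3-diketone. The fallback comes back to the route at 9, which is closed to 10 by K2CO3 in DMF as in the second stage of step 3.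

Step 4. The exchange may stall after the first fluoride, because the new alkoxy group weakens the activation by the carbonyl, and forcing may lead to alkoxide attack at C2 with opening of the pyranone. The fallback finishes the second C–F to C–O exchange with a weakly basic α-effect nucleophile that acts as a hydroxide surrogate. It sets out from 12, obtained by stopping step 4 at the monoether stage (about 1.1 equiv of alkoxide, rt) and isolating it. (E)-Benzaldoxime and K2CO3 in DMSO at 70 °C should displace the C5 fluoride to give the O-aryl oxime ether (E)-benzaldehyde O-{7-(allyloxy)-2-[4-(allyloxy)-2-methoxyphenyl]-3-(3-methylbut-2-en-1-yl)-4-oxo-4H-chromen-5-yl}oxime F2. In the same flask base-induced elimination of benzonitrile should give 7-(allyloxy)-2-[4-(allyloxy)-2-methoxyphenyl]-5-hydroxy-3-(3-methylbut-2-en-1-yl)-4H-chromen-4-one F3. Pd(PPh3)4 and morpholine in THF then remove the two remaining allyl groups, so the fallback comes back to the route at 14. If the first substitution were to take place at C5 instead, the regioisomeric monoether would converge on 14 by the same sequence.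

Step 2. Proton transfer between the mono-alkylated ketone and unreacted enolate may lead to double alkylation and return of unalkylated ketone. The fallback alkylates a stabilised β-keto ester enolate, which takes only one prenyl group under mild base, and then removes the ester. It sets out from 3: NaH and dimethyl carbonate in THF at reflux (Claisen condensation) should give methyl 3-[4-(allyloxy)-2-methoxyphenyl]-3-oxopropanoate F4. K2CO3 and prenyl bromide in acetone should give methyl 2-[4-(allyloxy)-2-methoxybenzoyl]-5-methylhex-4-enoate F5 (racemic; the stereocentre is lost in the next operation). Krapcho dealkoxycarbonylation (LiCl, wet DMSO, 130 °C) should then deliver the ketone, so the fallback comes back to the route at 6.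

Further compounds
F1 | step 3 | 1-[4-(allyloxy)-2-methoxyphenyl]-2-[hydroxy(2,4,6-trifluorophenyl)methyl]-5-methylhex-4-en-1-one (diastereomer mixture, racemic) | C=CCOc1ccc(C(=O)C(CC=C(C)C)C(O)c2c(F)cc(F)cc2F)c(OC)c1
F2 | step 4 | (E)-benzaldehyde O-{7-(allyloxy)-2-[4-(allyloxy)-2-methoxyphenyl]-3-(3-methylbut-2-en-1-yl)-4-oxo-4H-chromen-5-yl}oxime | C=CCOc1ccc(-c2oc3cc(OCC=C)cc(O/N=C/c4ccccc4)c3c(=O)c2CC=C(C)C)c(OC)c1
F3 | step 4 | 7-(allyloxy)-2-[4-(allyloxy)-2-methoxyphenyl]-5-hydroxy-3-(3-methylbut-2-en-1-yl)-4H-chromen-4-one | C=CCOc1ccc(-c2oc3cc(OCC=C)cc(O)c3c(=O)c2CC=C(C)C)c(OC)c1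
F4 | step 2 | methyl 3-[4-(allyloxy)-2-methoxyphenyl]-3-oxopropanoate | COC(=O)CC(=O)c1ccc(OCC=C)cc1OC
F5 | step 2 | methyl 2-[4-(allyloxy)-2-methoxybenzoyl]-5-methylhex-4-enoate (racemic) | COC(=O)C(CC=C(C)C)C(=O)c1ccc(OCC=C)cc1OC
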